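**Retrosynthetic overview**
- The target comes from one global hydrogenolysis of a protected dimer (eleven benzyl ethers, two 4-methylbenzyl ethers, two blocking C–Br bonds).
- The protected dimer is cut at the interflavan C4(ring C)–C8(ring D) bond and at the C4–C4a bond of ring F in one retron. This gives a C4-activated, C8-bromo-capped, perbenzylated epigallocatechin gallate (rings A, C, B from natural epigallocatechin, galloyl ring G by esterification) and an acyclic aryl ether epoxide carrying rings D and E.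
- Enabling feature: ring D is a phloroglucinol ring. While ring F is open, the two carbons flanking the O1-bearing carbon C8a (later C4a and C8) are equivalent by symmetry, and the third nucleophilic carbon (later C6) is blocked by bromine. One carbon takes the C4 cation of ring C and the other opens the terminal epoxide C3–C4 (strain release), in either order.
- The aryl ether epoxide comes from a Mitsunobu etherification (inversion at the later C2) of an erythro aryl epoxy alcohol (Sharpless kinetic resolution, sets C2 and C3) with 4-bromo-3,5-bis(4-methylbenzyloxy)phenol (C–H borylation/oxidation of a 2-bromoresorcinol diether).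
- Ring order: rings A, B, C (natural product) and D, E, G (commercial aromatics) exist from the start; ring F (O1, C2, C3, C4, C4a, C8a of the lower unit) is the only ring built and is closed last.

Key step: step 10

Remark: (−)-epigallocatechin, 3,4,5-tris(benzyloxy)benzoic acid, 3,4,5-tris(benzyloxy)benzaldehyde and 2-bromoresorcinol are taken as commercial; the two bromine atoms are temporary blocking groups that leave in the last step.

Step 1
Reactants: 1 (−)-epigallocatechin
Product: 2 5,7,3',4',5'-penta-O-benzyl-(−)-epigallocatechin (2R,3R; 3-OH free)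
Conditions: BnBr (5.2 equiv), K2CO3, DMF, N2, −10 °C → rt
Reagents that add atoms: benzyl bromide, BrCc1ccccc1
Why: Williamson etherification, in which the five phenols are far more acidic than the secondary 3-OH, so that K2CO3/BnBr should benzylate them selectively while C2 and C3 of the natural product stay untouched at low temperature.

Step 2
Reactants: 2 5,7,3',4',5'-penta-O-benzyl-(−)-epigallocatechin
Product: 3 8-bromo-5,7,3',4',5'-penta-O-benzyl-(−)-epigallocatechin
Conditions: NBS (1.0 equiv), CH2Cl2, −78 °C → 0 °C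
Reagents that add atoms: N-bromosuccinimide, O=C1CCC(=O)N1Br
Why: Electrophilic aromatic bromination, in which C8 of ring A (flanked by the ring oxygen O1 and 7-OBn) is the most nucleophilic and least hindered aryl carbon, so that one equivalent of NBS should cap it in preference to C6 and to ring B.

Step 3
Reactants: 3 8-bromo-5,7,3',4',5'-penta-O-benzyl-(−)-epigallocatechin
Product: 4 8-bromo-4β-(2-ethoxyethoxy)-5,7,3',4',5'-penta-O-benzyl-(−)-epigallocatechin (2,3-cis-3,4-trans)
Conditions: DDQ (2 equiv), 2-ethoxyethanol (excess), CH2Cl2, rt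
Reagents that add atoms: 2-ethoxyethanol, CCOCCO
Why: DDQ benzylic oxidation (hydride abstraction from C4 to a cation stabilised by the 5,7-dialkoxy ring A) with capture by the alcohol on the β face, anti to the 3-OH and the 2-aryl group, should give the 3,4-trans ether; the C4 configuration is erased again on ionisation in step 10.

Step 4
Reactants: 4 8-bromo-4β-(2-ethoxyethoxy)-5,7,3',4',5'-penta-O-benzyl-(−)-epigallocatechin; 5 3,4,5-tris(benzyloxy)benzoic acid
Product: 6 8-bromo-4β-(2-ethoxyethoxy)-5,7,3',4',5'-penta-O-benzyl-3-O-[3,4,5-tris(benzyloxy)benzoyl]-(−)-epigallocatechin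
Conditions: DCC, DMAP, CH2Cl2, rt
Reagents that add atoms: none
Why: Steglich esterification of the hindered 3-OH with the protected gallic acid, which touches no stereocentre.

Step 5
Reactants: 7 2-bromobenzene-1,3-diol (2-bromoresorcinol)
Product: 8 2-bromo-1,3-bis[(4-methylbenzyl)oxy]benzene
Conditions: 4-methylbenzyl bromide (2.2 equiv), K2CO3, DMF, 60 °C
Reagents that add atoms: 4-methylbenzyl bromide, Cc1ccc(CBr)cc1
Why: Williamson etherification of both phenols; the 4-methylbenzyl group is chosen because its para-disubstituted ring offers no unhindered C–H bond to the next step and because it is removed by hydrogenolysis like benzyl.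

Step 6
Reactants: 8 2-bromo-1,3-bis[(4-methylbenzyl)oxy]benzene
Product: 10 4-bromo-3,5-bis[(4-methylbenzyl)oxy]phenol, via aryl pinacol boronate 9 (not isolated)
Conditions: [Ir(OMe)(cod)]2 (1.5 mol %), 4,4'-di-tert-butyl-2,2'-bipyridine (3 mol %), B2pin2 (0.6 equiv), THF, 80 °C; then aq. H2O2, NaOH, 0 °C → rt
Reagents that add atoms: bis(pinacolato)diboron, B1(OC(C)(C)C(C)(C)O1)B1OC(C)(C)C(C)(C)O1 (boryl group of 9, not kept in 10); hydrogen peroxide, OO (phenol oxygen of 10)
Why: Sterically controlled iridium-catalysed C–H borylation should reach only C5 of the central ring, the one C–H bond with no ortho substituent, and basic peroxide oxidation of the C–B bond then gives the phenol with the aryl bromide intact.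

Step 7
Reactants: 11 3,4,5-tris(benzyloxy)benzaldehyde
Product: 12 rac-1-[3,4,5-tris(benzyloxy)phenyl]prop-2-en-1-ol
Conditions: CH2=CHMgBr, THF, −78 °C → 0 °C; then H2O
Reagents that add atoms: vinylmagnesium bromide, C=C[Mg]Br
Why: Grignard 1,2-addition to the aldehyde gives the racemic secondary allylic alcohol needed for the resolution.

Step 8
Reactants: 12 rac-1-[3,4,5-tris(benzyloxy)phenyl]prop-2-en-1-ol
Product: 13 (S)-[(2R)-oxiran-2-yl][3,4,5-tris(benzyloxy)phenyl]methanol (erythro)
Conditions: Ti(OiPr)4, L-(+)-DIPT, t-BuOOH (0.6 equiv), 4 Å MS, CH2Cl2, −20 °C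
Reagents that add atoms: tert-butyl hydroperoxide, CC(C)(C)OO
Why: Sharpless asymmetric epoxidation run as a kinetic resolution, in which the (R)-alcohol should be epoxidised fast and erythro-selectively (the tartrate fixes the alkene face and thus the later C3; the resolution selects the carbinol centre) while the (S)-alcohol is left behind.

Step 9
Reactants: 13 (S)-[(2R)-oxiran-2-yl][3,4,5-tris(benzyloxy)phenyl]methanol; 10 4-bromo-3,5-bis[(4-methylbenzyl)oxy]phenol
Product: 14 (2R)-2-[(R)-{4-bromo-3,5-bis[(4-methylbenzyl)oxy]phenoxy}[3,4,5-tris(benzyloxy)phenyl]methyl]oxirane (threo)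
Conditions: PPh3, DIAD, toluene, 0 °C → rt
Reagents that add atoms: none
Why: Mitsunobu reaction, in which the acidic, unhindered phenol displaces the activated benzylic oxygen with inversion and so turns the erythro alcohol into the threo aryl ether with the (R) configuration needed at the later C2; the adjacent epoxide and the flanked, weakened para-alkoxy donor of ring E disfavour ionisation.

Step 10
Reactants: 6 8-bromo-4β-(2-ethoxyethoxy)-5,7,3',4',5'-penta-O-benzyl-3-O-[3,4,5-tris(benzyloxy)benzoyl]-(−)-epigallocatechin; 14 (2R)-2-[(R)-{4-bromo-3,5-bis[(4-methylbenzyl)oxy]phenoxy}[3,4,5-tris(benzyloxy)phenyl]methyl]oxirane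
Product: 16 8-bromo-5,7,3',4',5'-penta-O-benzyl-3-O-[3,4,5-tris(benzyloxy)benzoyl]-(−)-epigallocatechin-(4β→8)-[6-bromo-3',4',5'-tri-O-benzyl-5,7-bis-O-(4-methylbenzyl)-(−)-epigallocatechin] (lower 3-OH free), via interflavan-coupled epoxide 15 (not isolated)
Conditions: AuCl3 (5 mol %), AgOSO2CF3 (AgOTf, 15 mol %), 4 Å MS, CH2Cl2, −40 °C → rt; aq. NaHCO3
Reagents that add atoms: none
Why: Proposed new method: one cationic trivalent gold triflate, formed from AuCl3 and AgOTf, is meant to serve two Friedel–Crafts events on ring D of 14: it ionises the C4 ether of 6 to the benzylic cation stabilised by ring A, which one of the two equivalent carbons ortho to the ether oxygen captures to give 15, and it then activates the terminal epoxide, whose CH2 carbon is attacked by the remaining ortho carbon. The closest known reaction types are the triflate Lewis acid mediated C4 arylation of 4-alkoxyflavan-3-ol derivatives by phloroglucinol-type arenes and the AuCl3/AgOTf-catalysed cycloalkylation of aryl ethers of 1-aryl-2,3-epoxypropan-1-ols to flavan-3-ols; their merger in one flask on an open ring D is the new element. Ring F closes by a 6-endo-tet epoxy-arene Friedel–Crafts alkylation (C4–C4a bond) driven by release of the epoxide strain, favoured over the 5-exo mode because the terminal carbon is the unhindered site of an SN2-like opening. The new stereocentre C4 of ring C is set by attack on the β face, anti to the 2-aryl group and to the 3-O-galloyl group that can bridge the cation on the α face, which gives the 3,4-trans (4β) bond, while C2 and C3 of ring F are carried over unchanged from 14 because only the terminal C–O bond of the epoxide breaks. The step needs cross-coupling instead of self-condensation and one defined carbon of ring D: the C8 bromine silences ring A of 6, and in 14 the two reacting carbons are equivalent while the only other nucleophilic carbon bears bromine, so that either order of the two events ends in the 4→8 connectivity.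

Step 11
Reactants: 16 protected dimer (name as in step 10)
Product: 17 (−)-epigallocatechin 3-O-gallate-(4β→8)-(−)-epigallocatechin (upper unit 2R,3R,4R; lower unit 2R,3R)
Conditions: H2 (1 atm), Pd(OH)2/C, Et3N (2.2 equiv), THF/MeOH/H2O, rt
Reagents that add atoms: none
Why: Heterogeneous hydrogenolysis should cleave the eleven benzyl and two 4-methylbenzyl ethers and, with Et3N as HBr scavenger, both aryl C–Br bonds, while the gallate ester, the interflavan bond and the five stereocentres are not affected.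

**Compound list**
1 | (−)-epigallocatechin | O[C@@H]1Cc2c(O)cc(O)cc2O[C@@H]1c1cc(O)c(O)c(O)c1 | starting material
2 | 5,7,3',4',5'-penta-O-benzyl-(−)-epigallocatechin | O[C@@H]1Cc2c(OCc3ccccc3)cc(OCc3ccccc3)cc2O[C@@H]1c1cc(OCc2ccccc2)c(OCc2ccccc2)c(OCc2ccccc2)c1 | intermediate
3 | 8-bromo-5,7,3',4',5'-penta-O-benzyl-(−)-epigallocatechin | O[C@@H]1Cc2c(OCc3ccccc3)cc(OCc3ccccc3)c(Br)c2O[C@@H]1c1cc(OCc2ccccc2)c(OCc2ccccc2)c(OCc2ccccc2)c1 | intermediate
4 | 8-bromo-4β-(2-ethoxyethoxy)-5,7,3',4',5'-penta-O-benzyl-(−)-epigallocatechin (2,3-cis-3,4-trans) | O[C@@H]1[C@@H](OCCOCC)c2c(OCc3ccccc3)cc(OCc3ccccc3)c(Br)c2O[C@@H]1c1cc(OCc2ccccc2)c(OCc2ccccc2)c(OCc2ccccc2)c1 | intermediate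
5 | 3,4,5-tris(benzyloxy)benzoic acid | OC(=O)c1cc(OCc2ccccc2)c(OCc2ccccc2)c(OCc2ccccc2)c1 | starting material
6 | 8-bromo-4β-(2-ethoxyethoxy)-5,7,3',4',5'-penta-O-benzyl-3-O-[3,4,5-tris(benzyloxy)benzoyl]-(−)-epigallocatechin | O=C(O[C@@H]1[C@@H](OCCOCC)c2c(OCc3ccccc3)cc(OCc3ccccc3)c(Br)c2O[C@@H]1c1cc(OCc2ccccc2)c(OCc2ccccc2)c(OCc2ccccc2)c1)c1cc(OCc2ccccc2)c(OCc2ccccc2)c(OCc2ccccc2)c1 | intermediate
7 | 2-bromobenzene-1,3-diol | Oc1cccc(O)c1Br | starting material
8 | 2-bromo-1,3-bis[(4-methylbenzyl)oxy]benzene | Cc1ccc(COc2cccc(OCc3ccc(C)cc3)c2Br)cc1 | intermediate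
9 | 2-{4-bromo-3,5-bis[(4-methylbenzyl)oxy]phenyl}-4,4,5,5-tetramethyl-1,3,2-dioxaborolane | Cc1ccc(COc2cc(B3OC(C)(C)C(C)(C)O3)cc(OCc3ccc(C)cc3)c2Br)cc1 | intermediate (not isolated)
10 | 4-bromo-3,5-bis[(4-methylbenzyl)oxy]phenol | Cc1ccc(COc2cc(O)cc(OCc3ccc(C)cc3)c2Br)cc1 | intermediate
11 | 3,4,5-tris(benzyloxy)benzaldehyde | O=Cc1cc(OCc2ccccc2)c(OCc2ccccc2)c(OCc2ccccc2)c1 | starting material
12 | rac-1-[3,4,5-tris(benzyloxy)phenyl]prop-2-en-1-ol | OC(C=C)c1cc(OCc2ccccc2)c(OCc2ccccc2)c(OCc2ccccc2)c1 | intermediate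
13 | (S)-[(2R)-oxiran-2-yl][3,4,5-tris(benzyloxy)phenyl]methanol | O[C@H]([C@H]1CO1)c1cc(OCc2ccccc2)c(OCc2ccccc2)c(OCc2ccccc2)c1 | intermediate
14 | (2R)-2-[(R)-{4-bromo-3,5-bis[(4-methylbenzyl)oxy]phenoxy}[3,4,5-tris(benzyloxy)phenyl]methyl]oxirane | Cc1ccc(COc2cc(O[C@@H]([C@H]3CO3)c3cc(OCc4ccccc4)c(OCc4ccccc4)c(OCc4ccccc4)c3)cc(OCc3ccc(C)cc3)c2Br)cc1 | intermediate
15 | 8-bromo-5,7,3',4',5'-penta-O-benzyl-3-O-[3,4,5-tris(benzyloxy)benzoyl]-4β-{3-bromo-2,4-bis[(4-methylbenzyl)oxy]-6-[(R)-[(2R)-oxiran-2-yl][3,4,5-tris(benzyloxy)phenyl]methoxy]phenyl}-(−)-epigallocatechin | O=C(O[C@@H]1[C@@H](c2c(OCc4ccc(C)cc4)c(Br)c(OCc4ccc(C)cc4)cc2O[C@@H]([C@H]3CO3)c2cc(OCc3ccccc3)c(OCc3ccccc3)c(OCc3ccccc3)c2)c2c(OCc3ccccc3)cc(OCc3ccccc3)c(Br)c2O[C@@H]1c1cc(OCc2ccccc2)c(OCc2ccccc2)c(OCc2ccccc2)c1)c1cc(OCc2ccccc2)c(OCc2ccccc2)c(OCc2ccccc2)c1 | intermediate (not isolated)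
16 | 8-bromo-5,7,3',4',5'-penta-O-benzyl-3-O-[3,4,5-tris(benzyloxy)benzoyl]-(−)-epigallocatechin-(4β→8)-[6-bromo-3',4',5'-tri-O-benzyl-5,7-bis-O-(4-methylbenzyl)-(−)-epigallocatechin] | O=C(O[C@@H]1[C@@H](c2c(OCc4ccc(C)cc4)c(Br)c(OCc4ccc(C)cc4)c3c2O[C@H](c2cc(OCc4ccccc4)c(OCc4ccccc4)c(OCc4ccccc4)c2)[C@H](O)C3)c2c(OCc3ccccc3)cc(OCc3ccccc3)c(Br)c2O[C@@H]1c1cc(OCc2ccccc2)c(OCc2ccccc2)c(OCc2ccccc2)c1)c1cc(OCc2ccccc2)c(OCc2ccccc2)c(OCc2ccccc2)c1 | intermediate
17 | (−)-epigallocatechin 3-O-gallate-(4β→8)-(−)-epigallocatechin | O=C(O[C@@H]1[C@@H](c2c(O)cc(O)c3c2O[C@H](c2cc(O)c(O)c(O)c2)[C@H](O)C3)c2c(O)cc(O)cc2O[C@@H]1c1cc(O)c(O)c(O)c1)c1cc(O)c(O)c(O)c1 | target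

Total step count: 11. Longest linear sequence: 6 steps (steps 1, 2, 3, 4, 10, 11); the other two branches (steps 5, 6 and steps 7, 8) join at step 9.

**Steps most likely to fail**

Step 10 (proposed new method). The single catalyst may not serve both events. The liberated 2-ethoxyethanol or triflate may open the activated epoxide, the epoxide may rearrange to a carbonyl compound (Meinwald-type), the intermolecular arylation at a doubly flanked carbon of a brominated ring may be too slow, or 4-methylbenzyl ethers may be lost to the Lewis acid. The fallback uses known chemistry, sets out from 14 and returns at 16. Compound 14 alone is cyclised with AuCl3/AgOTf in CH2Cl2 (the established gold-catalysed epoxy-arene cycloalkylation) to (2R,3R)-6-bromo-5,7-bis[(4-methylbenzyl)oxy]-2-[3,4,5-tris(benzyloxy)phenyl]chroman-3-ol F1. F1 is then coupled with 6 under Me3SiOSO2CF3 in CH2Cl2 at −78 °C (the established C4 arylation), C8 being the only free carbon of ring D, to give 16.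

Step 9. Ionisation at the activated benzylic carbon would erode the inversion and give erythro/threo mixtures; elimination and attack of the phenoxide on the epoxide are further losses. The fallback sets out from 11 (joined by 10) and returns at 14.
- Horner–Wadsworth–Emmons olefination of 11 (triethyl phosphonoacetate, NaH, THF) gives ethyl (E)-3-[3,4,5-tris(benzyloxy)phenyl]prop-2-enoate F2.
- Reduction with iBu2AlH (CH2Cl2, −78 °C) gives (E)-3-[3,4,5-tris(benzyloxy)phenyl]prop-2-en-1-ol F3.
- Sharpless asymmetric epoxidation (Ti(OiPr)4, L-(+)-DET, t-BuOOH, 4 Å MS, CH2Cl2, −20 °C) gives [(2S,3S)-3-[3,4,5-tris(benzyloxy)phenyl]oxiran-2-yl]methanol F4.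
- The phenoxide of 10 (NaOH, H2O/t-BuOH, 60 °C) opens F4 at the benzylic carbon with inversion to (2S,3R)-3-{4-bromo-3,5-bis[(4-methylbenzyl)oxy]phenoxy}-3-[3,4,5-tris(benzyloxy)phenyl]propane-1,2-diol F5.
- Silylation of the primary hydroxyl (TBSCl, imidazole, CH2Cl2) gives (2S,3R)-1-[(tert-butyldimethylsilyl)oxy]-3-{4-bromo-3,5-bis[(4-methylbenzyl)oxy]phenoxy}-3-[3,4,5-tris(benzyloxy)phenyl]propan-2-ol F6.
- Mesylation (MsCl, Et3N) gives (2S,3R)-1-[(tert-butyldimethylsilyl)oxy]-3-{4-bromo-3,5-bis[(4-methylbenzyl)oxy]phenoxy}-3-[3,4,5-tris(benzyloxy)phenyl]propan-2-yl methanesulfonate F7.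
- Bu4NF (THF) removes the silyl group, and the primary alkoxide displaces the mesylate with inversion at the secondary carbon to give 14.

Step 8. Epoxidation of a monosubstituted vinyl group is slow, and the acid-sensitive aryl epoxy alcohol may be opened or rearranged by the titanium Lewis acid, so that the resolution stays incomplete and material is lost. The fallback sets out from 11 and returns at 13. Catalytic enantioselective addition of Zn(CH=CH2)2 to 11 in the presence of a chiral 3-exo-aminoisoborneol ligand (antipode chosen for the (R)-alcohol) gives (R)-1-[3,4,5-tris(benzyloxy)phenyl]prop-2-en-1-ol F8. F8 is epoxidised in the reagent-matched sense (Ti(OiPr)4, L-(+)-DIPT, t-BuOOH, 4 Å MS, CH2Cl2, −20 °C) to full conversion to give 13.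

Further compounds
F1 | step 10 | (2R,3R)-6-bromo-5,7-bis[(4-methylbenzyl)oxy]-2-[3,4,5-tris(benzyloxy)phenyl]chroman-3-ol | O[C@@H]1Cc2c(OCc3ccc(C)cc3)c(Br)c(OCc3ccc(C)cc3)cc2O[C@@H]1c1cc(OCc2ccccc2)c(OCc2ccccc2)c(OCc2ccccc2)c1
F2 | step 9 | ethyl (E)-3-[3,4,5-tris(benzyloxy)phenyl]prop-2-enoate | CCOC(=O)/C=C/c1cc(OCc2ccccc2)c(OCc2ccccc2)c(OCc2ccccc2)c1
F3 | step 9 | (E)-3-[3,4,5-tris(benzyloxy)phenyl]prop-2-en-1-ol | OC/C=C/c1cc(OCc2ccccc2)c(OCc2ccccc2)c(OCc2ccccc2)c1
F4 | step 9 | [(2S,3S)-3-[3,4,5-tris(benzyloxy)phenyl]oxiran-2-yl]methanol | OC[C@@H]1O[C@H]1c1cc(OCc2ccccc2)c(OCc2ccccc2)c(OCc2ccccc2)c1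
F5 | step 9 | (2S,3R)-3-{4-bromo-3,5-bis[(4-methylbenzyl)oxy]phenoxy}-3-[3,4,5-tris(benzyloxy)phenyl]propane-1,2-diol | OC[C@H](O)[C@H](Oc1cc(OCc2ccc(C)cc2)c(Br)c(OCc2ccc(C)cc2)c1)c1cc(OCc2ccccc2)c(OCc2ccccc2)c(OCc2ccccc2)c1
F6 | step 9 | (2S,3R)-1-[(tert-butyldimethylsilyl)oxy]-3-{4-bromo-3,5-bis[(4-methylbenzyl)oxy]phenoxy}-3-[3,4,5-tris(benzyloxy)phenyl]propan-2-ol | CC(C)(C)[Si](C)(C)OC[C@H](O)[C@H](Oc1cc(OCc2ccc(C)cc2)c(Br)c(OCc2ccc(C)cc2)c1)c1cc(OCc2ccccc2)c(OCc2ccccc2)c(OCc2ccccc2)c1
F7 | step 9 | (2S,3R)-1-[(tert-butyldimethylsilyl)oxy]-3-{4-bromo-3,5-bis[(4-methylbenzyl)oxy]phenoxy}-3-[3,4,5-tris(benzyloxy)phenyl]propan-2-yl methanesulfonate | CC(C)(C)[Si](C)(C)OC[C@H](OS(C)(=O)=O)[C@H](Oc1cc(OCc2ccc(C)cc2)c(Br)c(OCc2ccc(C)cc2)c1)c1cc(OCc2ccccc2)c(OCc2ccccc2)c(OCc2ccccc2)c1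
F8 | step 8 | (R)-1-[3,4,5-tris(benzyloxy)phenyl]prop-2-en-1-ol | O[C@H](C=C)c1cc(OCc2ccccc2)c(OCc2ccccc2)c(OCc2ccccc2)c1
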